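## The problem

Gnetucleistol F (27) is a 2,3-dihydro-1-benzofuran whose dihydrofuran ring (O1, C2, C3) is fused to ring A (C3a to C7a). C2 carries a 4-hydroxy-3,5-dimethoxyphenyl (syringyl) ring, C3 a hydroxymethyl group, C7 a methoxy group and C5 an (E)-3,5-dihydroxystyryl arm. The only stereocentres are the contiguous C2 (R) and C3 (S), trans to each other. Either centre can steer the other in a ring closure, because trans is the more stable arrangement, but the absolute configuration must come from outside. It is most reliably introduced on an open chain, where one reagent-controlled C2–C3 bond formation sets both centres. Ring A is 1,2,3,5-tetrasubstituted (alkyl at C3a, oxygen at C7a, methoxy at C7, vinyl at C5), a pattern that electrophilic substitution directed by the methoxy group would not deliver. Three features are fragile. The benzylic C2–O1 ether, para to a phenol, can open to a quinone methide under acid or strong base and scramble C2. The electron-rich stilbene excludes hydrogenolysis, strong acid and oxidants. Three phenols and a primary alcohol must be unmasked together under mild conditions. The enabling feature is that O1 sits on C7a, para to C5: with C5 at the aldehyde oxidation level, a C7a–F bond is activated for addition–elimination by the C2 oxygen, and the same aldehyde later serves as the handle for the stilbene. In the open chain the C2 hydroxyl and the primary hydroxyl are equally distant from C7a, so the primary one must be blocked before ring closure.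

## Retrosynthesis

**27 from 26.** Only protecting-group bonds are cut: three aryl methoxymethyl ethers and one trityl ether. All four leave in a single mild acid methanolysis. Trityl is placed on the primary oxygen instead of a fourth methoxymethyl group because an alkyl methoxymethyl ether needs acid strong enough to ionise C2–O1. Trityl also goes on the primary hydroxyl with high selectivity and cannot migrate under base.

**26 from 20 and 24.** The stilbene C=C is cut. A Horner–Wadsworth–Emmons reaction between the C5 aldehyde 20 and the benzylic phosphonate 24 should give the E alkene. A Heck coupling at a C5 halide was the neighbouring choice, but a halide would not activate ring A for the ring closure, whereas the aldehyde serves both purposes. Phosphonate 24 is reached from 3,5-dihydroxybenzyl alcohol (21) through 22 and 23.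

**20 from 18.** The C7a–O1 bond is cut. Cutting C2–O1 instead would require a free ring A phenol and closure at a benzylic cation or quinone methide, leaving C2 under thermodynamic control only. Cutting C3–C3a would create a stereocentre during the closure. Displacement of fluoride at C7a touches neither stereocentre. The precursor 18 is acyclic, with two stereocentres, one fluoride and one aldehyde. The forward step requires that only the C2 alkoxide attacks and that the aldehyde survives the base.

**18 from 15.** These are functional-group changes only. The primary hydroxyl of 17 is tritylated. The aldehyde of 17 is released from the dioxolane of 16 before tritylation, so the trityl ether never meets aqueous acid. Diol 16 comes from reductive removal of the auxiliary from 15.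

**15 from 10 and 12.** The C2–C3 bond is cut as an auxiliary-controlled syn aldol between the arylacetyl imide 10 and protected syringaldehyde 12. This sets both stereocentres in one step, and the syn chain maps onto the trans ring. The forward reaction requires the ring A aldehyde to be masked (dioxolane) through enolisation and hydride reduction. Aldehyde 12 is one step from syringaldehyde (11).

**10 from 1.** The N-acyl bond is cut to acid 7 and (R)-4-benzyl-2-oxazolidinone (8). Acid 7 comes from ester 5. The aryl–CH2 bond of 5 is cut to iodide 4 (palladium-catalysed coupling with a zinc ester enolate). The C–I bond of 4 is cut to aryllithium 3, formed by fluorine-directed ortho-metalation of acetal 2. Compound 2 is the acetal of 4-fluoro-3-methoxybenzaldehyde (1), which already has fluorine para to the formyl carbon and ortho to the methoxy group.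

## Roads not taken

**Alternative 1:** Paternò–Büchi oxetane, then transposition.
- **Cut:** C2–C3 and an O–CH2 bond of a 2,3-diaryloxetane. The oxetane is later opened at C2, with inversion, by the unmasked ring A phenol, releasing the C3 hydroxymethyl group.
- **Forward key step:** irradiation near 350 nm of silylated syringaldehyde A1 with the ring A styrene A2, in the presence of a chiral Lewis acid or hydrogen-bonding host, to give the trans oxetane A3.
- **Merits:** two simple aromatics are joined directly, both stereocentres arise in one step, and the route could be about half as long.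
- **Weak points:** the triplet aldehyde adds through a 1,4-biradical, so relative configuration depends on biradical lifetimes. Absolute control of an intermolecular aryl aldehyde–styrene photocycloaddition by a chiral host has no close model. The styrene triplet lies below that of the aldehyde, so energy transfer and styrene dimerisation compete. The aryl bromide is photolabile. The later opening must be a clean SN2 reaction at a carbon that readily ionises.
- **Comparison:** this road is clearly shorter and needs no auxiliary. Against that, the chosen plan takes both stereocentres from a very dependable auxiliary-controlled aldol, and its ring closure cannot disturb them.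

**Alternative 2:** ring A by (2+2+2) cyclotrimerisation.
- **Cut:** C3a–C7a, C4–C5 and C6–C7.
- **Forward key step:** Cp*RuCl(cod) or RhCl(PPh3)3 joins the borylated ynol-ether diyne A4 with 3,3-diethoxypropyne A5, closing ring A and the dihydrofuran ring together to give A6.
- **Merits:** three skeletal bonds and two rings form in one step, the stereocentres are spectators, and boron and acetal mark C7 and C5 for later conversion.
- **Weak points:** A4 already contains both stereocentres, so the stereochemical work (an aldol or its equivalent) is not saved. Alkynyl ethers of secondary benzylic alcohols are hard to prepare and rearrange thermally. The orientation of A5 (acetal at C5 or C6) is not secured by the substrate. Converting boron to methoxy costs two more steps.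
- **Comparison:** this road forms more bonds in its key step. The chosen plan starts from a ring A that already has the correct pattern and needs no regiochemical decision at the ring-forming stage.

**Alternative 3:** oxidative ring contraction of a flavanone.
- **Cut:** C3–C3a, formed by a 1,2-shift of ring A.
- **Forward key step:** trivalent iodine, PhI(OAc)2 with acid in an orthoformate medium, attacks the enol ether of the (2R)-flavanone A7 at its C3. Ring A migrates from the carbonyl carbon, giving the trans methyl ester A8.
- **Merits:** A7 is a few steps from simple materials through an asymmetric oxa-Michael cyclisation. C2 controls C3, because the ester-bearing centre equilibrates to trans. The ester is one reduction from the hydroxymethyl group. The step count is probably lower than in the chosen plan.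
- **Weak points:** C2 of a flavanone with an electron-rich 2-aryl group racemises by retro-oxa-Michael opening under the acidic conditions. The electron-rich syringyl ring is a better migrating group than the brominated ring A, so the isoflavone pathway and dehydrogenation to the flavone compete.
- **Comparison:** this road is equal or better in length and in trans control. The chosen plan has no racemisable intermediate after the aldol and no question of which group migrates.

Key step: step 11

## Route

Remark: atoms are numbered on the 2,3-dihydro-1-benzofuran core (O1, C2, C3, C3a, C4 to C7, C7a); ring A is its benzo ring; MOM = methoxymethyl, Tr = triphenylmethyl.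

Step 1
Reactants: 1 4-fluoro-3-methoxybenzaldehyde
Product: 2 2-(4-fluoro-3-methoxyphenyl)-1,3-dioxolane
Conditions: ethylene glycol, p-TsOH·H2O (cat.), toluene, reflux, Dean–Stark trap
Reagents that add atoms: ethylene glycol, OCCO
Why: Acid-catalysed acetalisation with azeotropic removal of water; the dioxolane masks the aldehyde against the organolithium, the boron enolate and the borohydride of later steps.

Step 2
Reactants: 2 2-(4-fluoro-3-methoxyphenyl)-1,3-dioxolane
Product: 4 2-(4-fluoro-3-iodo-5-methoxyphenyl)-1,3-dioxolane, via aryllithium 3 (not isolated)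
Conditions: s-BuLi, PMDTA, THF, −78 °C; then I2, −78 °C to rt
Reagents that add atoms: iodine, II
Why: Directed ortho-metalation: fluorine is the strongest acidifying ortho substituent, and triamine-complexed s-BuLi deprotonates by acidity, not by coordination, so the ring hydrogen next to fluorine should be removed in preference to the more hindered one between the methoxy group and the acetal. At −78 °C aryllithium 3 should not lose LiF, and iodine traps it.

Step 3
Reactants: 4 2-(4-fluoro-3-iodo-5-methoxyphenyl)-1,3-dioxolane
Product: 5 ethyl 2-[5-(1,3-dioxolan-2-yl)-2-fluoro-3-methoxyphenyl]acetate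
Conditions: BrZnCH2CO2Et (from BrCH2CO2Et and Zn dust, THF), Pd(dba)2 (cat.), P(t-Bu)3 (cat.), THF, rt to 50 °C
Reagents that add atoms: ethyl bromoacetate, CCOC(=O)CBr, used as its zinc reagent bromo(2-ethoxy-2-oxoethyl)zinc, CCOC(=O)C[Zn]Br
Why: Negishi-type coupling of a Reformatsky reagent (palladium-catalysed α-arylation of a zinc ester enolate): oxidative addition of zerovalent palladium into the C–I bond, transmetalation from zinc and reductive elimination. The nearly neutral zinc enolate should leave the acetal and the aryl fluoride untouched.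

Step 4
Reactants: 5 ethyl 2-[5-(1,3-dioxolan-2-yl)-2-fluoro-3-methoxyphenyl]acetate
Product: 7 2-[5-(1,3-dioxolan-2-yl)-2-fluoro-3-methoxyphenyl]acetic acid, via lithium carboxylate 6 (not isolated)
Conditions: LiOH·H2O, THF/H2O, 0 °C to rt; then 1 M HCl to pH 4, 0 °C
Reagents that add atoms: lithium hydroxide, [Li+].[OH-]
Why: Ester saponification; the dioxolane is stable to base and should survive a brief, cold acidification to pH 4.

Step 5
Reactants: 7 2-[5-(1,3-dioxolan-2-yl)-2-fluoro-3-methoxyphenyl]acetic acid; 8 (R)-4-benzyl-2-oxazolidinone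
Product: 10 (4R)-4-benzyl-3-{2-[5-(1,3-dioxolan-2-yl)-2-fluoro-3-methoxyphenyl]acetyl}-1,3-oxazolidin-2-one, via mixed pivalic anhydride 9 (not isolated)
Conditions: t-BuCOCl, Et3N, THF, −20 °C; then 8, LiCl, −20 °C to rt
Reagents that add atoms: none
Why: N-acylation of the oxazolidinone through a mixed anhydride with LiCl/amine activation; the nucleophile attacks the less hindered arylacetyl carbonyl, and no strong base meets the acidic benzylic position.

Step 6
Reactants: 11 syringaldehyde (4-hydroxy-3,5-dimethoxybenzaldehyde)
Product: 12 3,5-dimethoxy-4-(methoxymethoxy)benzaldehyde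
Conditions: MOMCl, i-Pr2NEt, CH2Cl2, 0 °C to rt
Reagents that add atoms: chloromethyl methyl ether, COCCl
Why: O-alkylation of the phenol to an acetal-type ether that is stable to base, fluoride and hydride and is removed by mild acid at the end.

Step 7
Reactants: 10 (4R)-4-benzyl-3-{2-[5-(1,3-dioxolan-2-yl)-2-fluoro-3-methoxyphenyl]acetyl}-1,3-oxazolidin-2-one; 12 3,5-dimethoxy-4-(methoxymethoxy)benzaldehyde
Product: 15 (4R)-4-benzyl-3-[(2R,3R)-2-[5-(1,3-dioxolan-2-yl)-2-fluoro-3-methoxyphenyl]-3-hydroxy-3-[3,5-dimethoxy-4-(methoxymethoxy)phenyl]propanoyl]-1,3-oxazolidin-2-one, via boron enolate 13 (not isolated), via boron aldolate 14 (not isolated)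
Conditions: n-Bu2BOTf, i-Pr2NEt, CH2Cl2, −78 to 0 °C; then 12, −78 to 0 °C; then pH 7 phosphate buffer, MeOH, 30% H2O2, 0 °C
Reagents that add atoms: none
Why: Evans syn aldol: soft enolisation gives the Z-boron enolate 13, which adds through a closed six-membered chair transition state on the enolate face away from the benzyl group of the (R)-auxiliary, with the oxazolidinone carbonyl turned away from the enolate oxygen. This sets both new centres (2R,3R) as the syn pair, and buffered peroxide then cleaves the boron aldolate 14.

Step 8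
Reactants: 15 (4R)-4-benzyl-3-[(2R,3R)-2-[5-(1,3-dioxolan-2-yl)-2-fluoro-3-methoxyphenyl]-3-hydroxy-3-[3,5-dimethoxy-4-(methoxymethoxy)phenyl]propanoyl]-1,3-oxazolidin-2-one
Product: 16 (1R,2S)-2-[5-(1,3-dioxolan-2-yl)-2-fluoro-3-methoxyphenyl]-1-[3,5-dimethoxy-4-(methoxymethoxy)phenyl]propane-1,3-diol
Conditions: LiBH4, MeOH (1 equiv), THF, 0 °C
Reagents that add atoms: none
Why: Reductive cleavage of the N-acyl oxazolidinone at the exocyclic carbonyl by LiBH4; the auxiliary is released, and the former α-carbon is no longer epimerisable (its descriptor changes to S only through the priority change).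

Step 9
Reactants: 16 (1R,2S)-2-[5-(1,3-dioxolan-2-yl)-2-fluoro-3-methoxyphenyl]-1-[3,5-dimethoxy-4-(methoxymethoxy)phenyl]propane-1,3-diol
Product: 17 3-[(1R,2S)-1,3-dihydroxy-1-[3,5-dimethoxy-4-(methoxymethoxy)phenyl]propan-2-yl]-4-fluoro-5-methoxybenzaldehyde
Conditions: 0.5 M aq. HCl/THF (1:3), 0 °C to rt
Reagents that add atoms: water, O
Why: Acid-catalysed acetal hydrolysis; a benzaldehyde dioxolane hydrolyses far faster than a formaldehyde-derived aryl MOM ether. The benzylic alcohol should not ionise in dilute acid, because its para oxygen is twisted out of conjugation by two ortho methoxy groups.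

Step 10
Reactants: 17 3-[(1R,2S)-1,3-dihydroxy-1-[3,5-dimethoxy-4-(methoxymethoxy)phenyl]propan-2-yl]-4-fluoro-5-methoxybenzaldehyde
Product: 18 4-fluoro-3-[(1R,2S)-1-hydroxy-1-[3,5-dimethoxy-4-(methoxymethoxy)phenyl]-3-(triphenylmethoxy)propan-2-yl]-5-methoxybenzaldehyde
Conditions: TrCl, Et3N, DMAP (cat.), CH2Cl2, rt
Reagents that add atoms: chlorotriphenylmethane, ClC(c1ccccc1)(c1ccccc1)c1ccccc1
Why: Tritylation; the bulk of the trityl group selects the primary hydroxyl over the hindered secondary benzylic one, and the resulting ether is stable to base and cannot migrate.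

Step 11
Reactants: 18 4-fluoro-3-[(1R,2S)-1-hydroxy-1-[3,5-dimethoxy-4-(methoxymethoxy)phenyl]-3-(triphenylmethoxy)propan-2-yl]-5-methoxybenzaldehyde
Product: 20 (2R,3S)-7-methoxy-2-[3,5-dimethoxy-4-(methoxymethoxy)phenyl]-3-[(triphenylmethoxy)methyl]-2,3-dihydro-1-benzofuran-5-carbaldehyde, via potassium alkoxide 19 (not isolated)
Conditions: KOt-Bu (1.1 equiv), THF (0.02 M), 0 °C to rt
Reagents that add atoms: none
Why: tert-Butoxide reversibly deprotonates the C2 hydroxyl of 18 to the alkoxide 19, whose oxygen adds to C7a, the fluorine-bearing carbon next to the side chain. The anionic σ-adduct is stabilised by delocalisation onto the para formyl group at C5, and loss of fluoride restores ring A (addition–elimination, SNAr). The closest known reaction type is the intramolecular etherification of para-carbonyl-activated aryl fluorides by alkoxides. The dihydrofuran ring closes in a 5-exo-trig mode by formation of O1–C7a. No stereocentre is formed or touched, since the C2–O and C3–C bonds stay intact, so the syn (1R,2S) chain from the aldol becomes the trans (2R,3S) ring. The step needs chemoselectivity between the two hydroxyls, which the trityl ether on the primary one secures. It also needs the aldehyde to survive, which the reversibility of alkoxide addition to a non-enolisable aldehyde, the low temperature and the dilution should secure. Displacement elsewhere is not possible, because ring A carries a single fluoride and the methoxy groups are not activated leaving groups.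

Step 12
Reactants: 21 3,5-dihydroxybenzyl alcohol
Product: 22 [3,5-bis(methoxymethoxy)phenyl]methanol
Conditions: MOMCl (2.2 equiv), K2CO3, acetone, 0 °C to rt
Reagents that add atoms: chloromethyl methyl ether, COCCl
Why: Phenol-selective O-alkylation: carbonate deprotonates only the two phenols, and the neutral benzylic alcohol reacts much more slowly.

Step 13
Reactants: 22 [3,5-bis(methoxymethoxy)phenyl]methanol
Product: 23 1-(bromomethyl)-3,5-bis(methoxymethoxy)benzene
Conditions: CBr4, PPh3, CH2Cl2, 0 °C
Reagents that add atoms: carbon tetrabromide, BrC(Br)(Br)Br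
Why: Appel bromination through an alkoxyphosphonium ion; the neutral conditions spare the MOM acetals, which HBr-generating reagents would not.

Step 14
Reactants: 23 1-(bromomethyl)-3,5-bis(methoxymethoxy)benzene
Product: 24 diethyl {[3,5-bis(methoxymethoxy)phenyl]methyl}phosphonate
Conditions: P(OEt)3 (neat), 120 °C
Reagents that add atoms: triethyl phosphite, CCOP(OCC)OCC
Why: Michaelis–Arbuzov reaction: SN2 attack of phosphorus on the benzylic bromide, then dealkylation of the phosphonium ion by bromide.

Step 15
Reactants: 20 (2R,3S)-7-methoxy-2-[3,5-dimethoxy-4-(methoxymethoxy)phenyl]-3-[(triphenylmethoxy)methyl]-2,3-dihydro-1-benzofuran-5-carbaldehyde; 24 diethyl {[3,5-bis(methoxymethoxy)phenyl]methyl}phosphonate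
Product: 26 (2R,3S)-5-[(E)-2-[3,5-bis(methoxymethoxy)phenyl]ethenyl]-7-methoxy-2-[3,5-dimethoxy-4-(methoxymethoxy)phenyl]-3-[(triphenylmethoxy)methyl]-2,3-dihydro-1-benzofuran, via phosphonate carbanion 25 (not isolated)
Conditions: KOt-Bu, THF, 0 °C; then 20, 0 °C to rt
Reagents that add atoms: none
Why: Horner–Wadsworth–Emmons olefination; reversible addition of the benzylic phosphonate carbanion to the aromatic aldehyde and elimination through the less crowded oxaphosphetane should give the E stilbene. Compound 20 has no enolisable or base-labile site.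

Step 16
Reactants: 26 (2R,3S)-5-[(E)-2-[3,5-bis(methoxymethoxy)phenyl]ethenyl]-7-methoxy-2-[3,5-dimethoxy-4-(methoxymethoxy)phenyl]-3-[(triphenylmethoxy)methyl]-2,3-dihydro-1-benzofuran
Product: 27 gnetucleistol F, 5-[(E)-2-[(2R,3S)-2-(4-hydroxy-3,5-dimethoxyphenyl)-3-(hydroxymethyl)-7-methoxy-2,3-dihydro-1-benzofuran-5-yl]ethenyl]benzene-1,3-diol
Conditions: HCl (about 1 M in MeOH), MeOH/THF, rt
Reagents that add atoms: none
Why: Acid-catalysed methanolysis (acetal exchange) of the trityl ether and the three aryl MOM ethers. All four groups should leave at room temperature, below the acidity at which the C2–O1 bond ionises, so the trans stereodiad should be kept.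

## Compound list

1 | 4-fluoro-3-methoxybenzaldehyde | COc1cc(C=O)ccc1F | starting material
2 | 2-(4-fluoro-3-methoxyphenyl)-1,3-dioxolane | COc1cc(C2OCCO2)ccc1F | intermediate
3 | [5-(1,3-dioxolan-2-yl)-2-fluoro-3-methoxyphenyl]lithium (formed in the flask) | [Li]c1cc(C2OCCO2)cc(OC)c1F | intermediate
4 | 2-(4-fluoro-3-iodo-5-methoxyphenyl)-1,3-dioxolane | COc1cc(C2OCCO2)cc(I)c1F | intermediate
5 | ethyl 2-[5-(1,3-dioxolan-2-yl)-2-fluoro-3-methoxyphenyl]acetate | CCOC(=O)Cc1cc(C2OCCO2)cc(OC)c1F | intermediate
6 | lithium 2-[5-(1,3-dioxolan-2-yl)-2-fluoro-3-methoxyphenyl]acetate (formed in the flask) | [Li+].[O-]C(=O)Cc1cc(C2OCCO2)cc(OC)c1F | intermediate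
7 | 2-[5-(1,3-dioxolan-2-yl)-2-fluoro-3-methoxyphenyl]acetic acid | OC(=O)Cc1cc(C2OCCO2)cc(OC)c1F | intermediate
8 | (R)-4-benzyl-2-oxazolidinone | O=C1N[C@H](Cc2ccccc2)CO1 | starting material
9 | 2-[5-(1,3-dioxolan-2-yl)-2-fluoro-3-methoxyphenyl]acetic 2,2-dimethylpropanoic anhydride (formed in the flask) | CC(C)(C)C(=O)OC(=O)Cc1cc(C2OCCO2)cc(OC)c1F | intermediate
10 | (4R)-4-benzyl-3-{2-[5-(1,3-dioxolan-2-yl)-2-fluoro-3-methoxyphenyl]acetyl}-1,3-oxazolidin-2-one | COc1cc(C2OCCO2)cc(CC(=O)N3C(=O)OC[C@H]3Cc4ccccc4)c1F | intermediate
11 | syringaldehyde (4-hydroxy-3,5-dimethoxybenzaldehyde) | COc1cc(C=O)cc(OC)c1O | starting material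
12 | 3,5-dimethoxy-4-(methoxymethoxy)benzaldehyde | COCOc1c(OC)cc(C=O)cc1OC | intermediate
13 | (Z)-dibutylboron enolate of 10 (formed in the flask) | CCCCB(CCCC)O/C(=C\c1cc(C2OCCO2)cc(OC)c1F)N1C(=O)OC[C@H]1Cc1ccccc1 | intermediate
14 | O-dibutylboryl aldolate of 15 (formed in the flask) | COc1cc([C@H](OB(CCCC)CCCC)[C@H](C(=O)N2C(=O)OC[C@H]2Cc2ccccc2)c2cc(C3OCCO3)cc(OC)c2F)cc(OC)c1OCOC | intermediate
15 | (4R)-4-benzyl-3-[(2R,3R)-2-[5-(1,3-dioxolan-2-yl)-2-fluoro-3-methoxyphenyl]-3-hydroxy-3-[3,5-dimethoxy-4-(methoxymethoxy)phenyl]propanoyl]-1,3-oxazolidin-2-one | COc1cc([C@H](O)[C@H](C(=O)N2C(=O)OC[C@H]2Cc2ccccc2)c2cc(C3OCCO3)cc(OC)c2F)cc(OC)c1OCOC | intermediate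
16 | (1R,2S)-2-[5-(1,3-dioxolan-2-yl)-2-fluoro-3-methoxyphenyl]-1-[3,5-dimethoxy-4-(methoxymethoxy)phenyl]propane-1,3-diol | COc1cc([C@H](O)[C@H](CO)c2cc(C3OCCO3)cc(OC)c2F)cc(OC)c1OCOC | intermediate
17 | 3-[(1R,2S)-1,3-dihydroxy-1-[3,5-dimethoxy-4-(methoxymethoxy)phenyl]propan-2-yl]-4-fluoro-5-methoxybenzaldehyde | COc1cc([C@H](O)[C@H](CO)c2cc(C=O)cc(OC)c2F)cc(OC)c1OCOC | intermediate
18 | 4-fluoro-3-[(1R,2S)-1-hydroxy-1-[3,5-dimethoxy-4-(methoxymethoxy)phenyl]-3-(triphenylmethoxy)propan-2-yl]-5-methoxybenzaldehyde | COc1cc([C@H](O)[C@H](COC(c2ccccc2)(c2ccccc2)c2ccccc2)c2cc(C=O)cc(OC)c2F)cc(OC)c1OCOC | intermediate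
19 | potassium alkoxide of 18 at the C2 oxygen (formed in the flask) | [K+].COc1cc([C@H]([O-])[C@H](COC(c2ccccc2)(c2ccccc2)c2ccccc2)c2cc(C=O)cc(OC)c2F)cc(OC)c1OCOC | intermediate
20 | (2R,3S)-7-methoxy-2-[3,5-dimethoxy-4-(methoxymethoxy)phenyl]-3-[(triphenylmethoxy)methyl]-2,3-dihydro-1-benzofuran-5-carbaldehyde | COc1cc([C@@H]2Oc3c(OC)cc(C=O)cc3[C@H]2COC(c4ccccc4)(c4ccccc4)c4ccccc4)cc(OC)c1OCOC | intermediate
21 | 3,5-dihydroxybenzyl alcohol | OCc1cc(O)cc(O)c1 | starting material
22 | [3,5-bis(methoxymethoxy)phenyl]methanol | COCOc1cc(CO)cc(OCOC)c1 | intermediate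
23 | 1-(bromomethyl)-3,5-bis(methoxymethoxy)benzene | COCOc1cc(CBr)cc(OCOC)c1 | intermediate
24 | diethyl {[3,5-bis(methoxymethoxy)phenyl]methyl}phosphonate | CCOP(=O)(Cc1cc(OCOC)cc(OCOC)c1)OCC | intermediate
25 | potassium carbanion of 24 (formed in the flask) | [K+].CCOP(=O)([CH-]c1cc(OCOC)cc(OCOC)c1)OCC | intermediate
26 | (2R,3S)-5-[(E)-2-[3,5-bis(methoxymethoxy)phenyl]ethenyl]-7-methoxy-2-[3,5-dimethoxy-4-(methoxymethoxy)phenyl]-3-[(triphenylmethoxy)methyl]-2,3-dihydro-1-benzofuran | COc1cc([C@@H]2Oc3c(OC)cc(/C=C/c4cc(OCOC)cc(OCOC)c4)cc3[C@H]2COC(c4ccccc4)(c4ccccc4)c4ccccc4)cc(OC)c1OCOC | intermediate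
27 | gnetucleistol F, 5-[(E)-2-[(2R,3S)-2-(4-hydroxy-3,5-dimethoxyphenyl)-3-(hydroxymethyl)-7-methoxy-2,3-dihydro-1-benzofuran-5-yl]ethenyl]benzene-1,3-diol | COc1cc([C@@H]2Oc3c(OC)cc(/C=C/c4cc(O)cc(O)c4)cc3[C@H]2CO)cc(OC)c1O | target

## Step count and least certain steps

Total step count: 16. Longest linear sequence: 12 steps (steps 1 to 5, 7 to 11, 15 and 16, from 1 to 27).

**Step 11 (key step).**
- Risk: hydride transfer from the benzylic alkoxide to the formyl group (Oppenauer- or Cannizzaro-type redox), or alkoxide addition to the aldehyde, may outrun the displacement. The formyl group is only a moderate activator, and the C7 methoxy group crowds C7a.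
- Fallback: it sets out from 18. Iodine in aqueous ammonia/THF at room temperature converts the formyl group into a nitrile, giving 4-fluoro-3-[(1R,2S)-1-hydroxy-1-[3,5-dimethoxy-4-(methoxymethoxy)phenyl]-3-(triphenylmethoxy)propan-2-yl]-5-methoxybenzonitrile F1. The nitrile activates C7a equally but cannot accept hydride or alkoxide irreversibly under the closure conditions. KN(SiMe3)2 in THF at 0 °C to room temperature then closes the ring to (2R,3S)-7-methoxy-2-[3,5-dimethoxy-4-(methoxymethoxy)phenyl]-3-[(triphenylmethoxy)methyl]-2,3-dihydro-1-benzofuran-5-carbonitrile F2. Reduction with i-Bu2AlH in toluene at −78 °C and mild aqueous hydrolysis of the aldimine returns to the route at 20.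

**Step 2.**
- Risk: deprotonation at the position between the methoxy group and the acetal, which coordination to lithium favours, or loss of LiF from 3 to an aryne if the temperature rises. Either leads to the wrong substitution pattern on ring A.
- Fallback: it sets out from 2 and replaces acidity control by steric control. Iridium-catalysed C–H borylation ([Ir(OMe)(cod)]2, 4,4'-di-tert-butyl-2,2'-bipyridine, B2pin2, THF, 60 °C) should functionalise only the C–H bond whose sole ortho neighbour is fluorine. This gives 2-[5-(1,3-dioxolan-2-yl)-2-fluoro-3-methoxyphenyl]-4,4,5,5-tetramethyl-1,3,2-dioxaborolane F3. A Suzuki–Miyaura-type coupling with ethyl bromoacetate (Pd(OAc)2, P(o-tol)3, K3PO4, THF/H2O, rt) returns to the route at 5.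

**Step 7.**
- Risk: the conjugated arylacetyl boron enolate adds slowly to the electron-rich aldehyde 12, so retro-aldol equilibration of aldolate 14 on warming may erode the syn selectivity. Activation of the dioxolane by the boron triflate is a second risk.
- Fallback: it sets out from 11 and changes the electronic character of the electrophile. Acylation with t-BuCOCl/Et3N/DMAP gives 4-formyl-2,6-dimethoxyphenyl 2,2-dimethylpropanoate F4, a more electrophilic aldehyde whose aldolate is less prone to reversal. The same boron aldol with 10 gives 4-[(1R,2R)-3-[(4R)-4-benzyl-2-oxo-1,3-oxazolidin-3-yl]-2-[5-(1,3-dioxolan-2-yl)-2-fluoro-3-methoxyphenyl]-1-hydroxy-3-oxopropyl]-2,6-dimethoxyphenyl 2,2-dimethylpropanoate F5. Excess LiBH4 (THF/MeOH, 0 °C to rt) removes both the auxiliary and the pivaloyl group to give 4-[(1R,2S)-2-[5-(1,3-dioxolan-2-yl)-2-fluoro-3-methoxyphenyl]-1,3-dihydroxypropyl]-2,6-dimethoxyphenol F6. Phenol-selective alkylation (MOMCl, K2CO3, acetone) returns to the route at 16.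

**Step 16.**
- Risk: once the syringyl phenol is free, acid can ionise C2–O1 (quinone-methide-type opening) while the slower resorcinol MOM ethers are still being cleaved. This would lead to epimerisation at C2 or capture by methanol.
- Fallback: it sets out from 20 and removes the resorcinol protecting groups from the plan. Wittig methylenation (Ph3PCH3Br, KOt-Bu, THF, 0 °C) gives (2R,3S)-5-ethenyl-7-methoxy-2-[3,5-dimethoxy-4-(methoxymethoxy)phenyl]-3-[(triphenylmethoxy)methyl]-2,3-dihydro-1-benzofuran F7. A Mizoroki–Heck coupling with commercial 5-iodobenzene-1,3-diol (Pd(OAc)2, P(o-tol)3, Et3N, DMF, 90 °C) gives 5-[(E)-2-[(2R,3S)-7-methoxy-2-[3,5-dimethoxy-4-(methoxymethoxy)phenyl]-3-[(triphenylmethoxy)methyl]-2,3-dihydro-1-benzofuran-5-yl]ethenyl]benzene-1,3-diol F8. A brief acid methanolysis (dilute HCl in MeOH, rt) then has to remove only the trityl ether and one aryl MOM ether, and returns to the route at 27.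

## Further compounds

F1 | step 11 | 4-fluoro-3-[(1R,2S)-1-hydroxy-1-[3,5-dimethoxy-4-(methoxymethoxy)phenyl]-3-(triphenylmethoxy)propan-2-yl]-5-methoxybenzonitrile | COc1cc([C@H](O)[C@H](COC(c2ccccc2)(c2ccccc2)c2ccccc2)c2cc(C#N)cc(OC)c2F)cc(OC)c1OCOC
F2 | step 11 | (2R,3S)-7-methoxy-2-[3,5-dimethoxy-4-(methoxymethoxy)phenyl]-3-[(triphenylmethoxy)methyl]-2,3-dihydro-1-benzofuran-5-carbonitrile | COc1cc([C@@H]2Oc3c(OC)cc(C#N)cc3[C@H]2COC(c4ccccc4)(c4ccccc4)c4ccccc4)cc(OC)c1OCOC
F3 | step 2 | 2-[5-(1,3-dioxolan-2-yl)-2-fluoro-3-methoxyphenyl]-4,4,5,5-tetramethyl-1,3,2-dioxaborolane | COc1cc(C2OCCO2)cc(B3OC(C)(C)C(C)(C)O3)c1F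
F4 | step 7 | 4-formyl-2,6-dimethoxyphenyl 2,2-dimethylpropanoate | COc1cc(C=O)cc(OC)c1OC(=O)C(C)(C)C
F5 | step 7 | 4-[(1R,2R)-3-[(4R)-4-benzyl-2-oxo-1,3-oxazolidin-3-yl]-2-[5-(1,3-dioxolan-2-yl)-2-fluoro-3-methoxyphenyl]-1-hydroxy-3-oxopropyl]-2,6-dimethoxyphenyl 2,2-dimethylpropanoate | COc1cc([C@H](O)[C@H](C(=O)N2C(=O)OC[C@H]2Cc2ccccc2)c2cc(C3OCCO3)cc(OC)c2F)cc(OC)c1OC(=O)C(C)(C)C
F6 | step 7 | 4-[(1R,2S)-2-[5-(1,3-dioxolan-2-yl)-2-fluoro-3-methoxyphenyl]-1,3-dihydroxypropyl]-2,6-dimethoxyphenol | COc1cc([C@H](O)[C@H](CO)c2cc(C3OCCO3)cc(OC)c2F)cc(OC)c1O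
F7 | step 16 | (2R,3S)-5-ethenyl-7-methoxy-2-[3,5-dimethoxy-4-(methoxymethoxy)phenyl]-3-[(triphenylmethoxy)methyl]-2,3-dihydro-1-benzofuran | COc1cc([C@@H]2Oc3c(OC)cc(C=C)cc3[C@H]2COC(c4ccccc4)(c4ccccc4)c4ccccc4)cc(OC)c1OCOC
F8 | step 16 | 5-[(E)-2-[(2R,3S)-7-methoxy-2-[3,5-dimethoxy-4-(methoxymethoxy)phenyl]-3-[(triphenylmethoxy)methyl]-2,3-dihydro-1-benzofuran-5-yl]ethenyl]benzene-1,3-diol | COc1cc([C@@H]2Oc3c(OC)cc(/C=C/c4cc(O)cc(O)c4)cc3[C@H]2COC(c4ccccc4)(c4ccccc4)c4ccccc4)cc(OC)c1OCOC
A1 | alternative 1 | 4-(tert-butyldimethylsilyloxy)-3,5-dimethoxybenzaldehyde | COc1cc(C=O)cc(OC)c1O[Si](C)(C)C(C)(C)C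
A2 | alternative 1 | (4-bromo-2-ethenyl-6-methoxyphenoxy)(tert-butyl)dimethylsilane | C=Cc1cc(Br)cc(OC)c1O[Si](C)(C)C(C)(C)C
A3 | alternative 1 | (2S,3S)-3-[5-bromo-2-(tert-butyldimethylsilyloxy)-3-methoxyphenyl]-2-[4-(tert-butyldimethylsilyloxy)-3,5-dimethoxyphenyl]oxetane (trans) | COc1cc([C@H]2OC[C@@H]2c2cc(Br)cc(OC)c2O[Si](C)(C)C(C)(C)C)cc(OC)c1O[Si](C)(C)C(C)(C)C
A4 | alternative 2 | (1R,2S)-configured diyne: 1-[4-(tert-butyldimethylsilyloxy)-3,5-dimethoxyphenyl]-2-[(tert-butyldimethylsilyloxy)methyl]but-3-yn-1-yl 2-(4,4,5,5-tetramethyl-1,3,2-dioxaborolan-2-yl)ethynyl ether | COc1cc([C@H](OC#CB2OC(C)(C)C(C)(C)O2)[C@H](CO[Si](C)(C)C(C)(C)C)C#C)cc(OC)c1O[Si](C)(C)C(C)(C)C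
A5 | alternative 2 | 3,3-diethoxyprop-1-yne | CCOC(OCC)C#C
A6 | alternative 2 | (2R,3S)-5-(diethoxymethyl)-7-(4,4,5,5-tetramethyl-1,3,2-dioxaborolan-2-yl)-3-[(tert-butyldimethylsilyloxy)methyl]-2-[4-(tert-butyldimethylsilyloxy)-3,5-dimethoxyphenyl]-2,3-dihydro-1-benzofuran | COc1cc([C@@H]2Oc3c(B4OC(C)(C)C(C)(C)O4)cc(C(OCC)OCC)cc3[C@H]2CO[Si](C)(C)C(C)(C)C)cc(OC)c1O[Si](C)(C)C(C)(C)C
A7 | alternative 3 | 4-[(2R)-6-bromo-8-methoxy-4-oxo-3,4-dihydro-2H-chromen-2-yl]-2,6-dimethoxyphenyl 2,2-dimethylpropanoate | COc1cc([C@H]2CC(=O)c3cc(Br)cc(OC)c3O2)cc(OC)c1OC(=O)C(C)(C)C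
A8 | alternative 3 | methyl (2R,3R)-5-bromo-2-[3,5-dimethoxy-4-(2,2-dimethylpropanoyloxy)phenyl]-7-methoxy-2,3-dihydro-1-benzofuran-3-carboxylate (trans) | COc1cc([C@@H]2Oc3c(OC)cc(Br)cc3[C@H]2C(=O)OC)cc(OC)c1OC(=O)C(C)(C)C
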